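The amounts first: these flasks hold the same substrate and the same impurity, and they differ in enzyme.

| flask | substrate | enzyme | impurity | remark |
|---|---|---|---|---|
| winter | 0.050 M | 25 µM | 8.3 µM | run made earlier |
| midnight | 0.050 M | 40 µM | 8.3 µM | run made earlier |
| flask | 0.050 M | 18 µM | 8.3 µM |  |

| run | time / h | product / % |
|---|---|---|
| winter | 5.00 | 22.8 |
| winter | 10.0 | 42.4 |
| winter | 15.0 | 60.4 |
| winter | 20.0 | 75.5 |
| winter | 25.0 | 87.0 |
| winter | 30.0 | 94.0 |
| winter | 40.0 | 99.3 |
| midnight | 5.00 | 39.8 |
| midnight | 10.0 | 72.3 |
| midnight | 15.0 | 92.3 |
| midnight | 20.0 | 99.1 |
| midnight | 25.0 | 99.8 |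
| midnight | 30.0 | 100.1 |
| midnight | 40.0 | 99.6 |

(scatter of a reading: 0.3 percentage points)

- factor on the rate of making product when 5.0% of the substrate are converted if enzyme is charged twice over
- factor on the rate when 5.0% of the substrate are converted if enzyme is charged at 200 µM instead



I follow the fraction of substrate left. In the first 5.00 h the winter run makes 22.8% and the midnight run 39.8%. Each curve then bends gently. Read between the readings, half of the substrate is left at 12.1 h in winter and 6.57 h at midnight. The knee comes late, after 25.0 h in winter and 15.0 h at midnight, and the curves level out at 99.3% and 99.6%.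

Those half times differ by a factor of 1.84, which is more than the 1.60 between the enzyme charges. So I subtract c(impurity) from c(enzyme), and the factor becomes 1.90. For the flask this gives 9.70 µM, my working enzyme, the charge of enzyme minus the charge of impurity, also called active enzyme. Taking rate as proportional to it, I reckon 2.86 for the doubled charge and 19.8 for 200 µM.

The forecast says 2.8 and 19.3, the second a little lower than mine, on the ground that “the impurity seems to titrate enzyme nearly stoichiometrically”.

The simulation gives 2.56 and 16.7, so the second is lower than the forecast.

    enzyme + impurity → spent catalyst (k = 3.91 × 10⁵ M⁻¹ h⁻¹)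
    complex → enzyme + product (k = 162 h⁻¹)
    substrate + enzyme ⇌ complex (K = 84.5 M⁻¹, k = 7.51 × 10⁵ M⁻¹ h⁻¹)

In the flask, working enzyme describes the state at 15.0 h: spent catalyst is then 46.1% of the catalyst charged, leaving 9.70 µM as enzyme and complex together, against my 9.70 µM. The question looks much earlier, at 1.39 h, when the share spent is 35.7%. The flask then still has 11.6 µM as enzyme and complex together, more than 9.70 µM. Setting the working enzyme of the 200 µM charge over this gives 16.6, beside the simulated 16.7. In the flask the apparent order in enzyme at that conversion is 1.6, in part because of the loss of enzyme and impurity to spent catalyst: without that loss it is 1.0.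

The numbers in the tables were computed with constants of no real substance; the scatter is artificial.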